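Atom numbers (C1 to O32) follow the heavy atoms in the order of the target SMILES. Ring A is the δ-lactone and ring B the cyclohexane.

## Structural features

The target is a pentacyclic C25 compound. Ring A, an α,β-unsaturated gem-dimethyl δ-lactone (C2–O4–C5–C7=C8–C9), is spiro-joined at C9 to ring B (C9–C10–C11–C12–C21–C22). Ring B is cis-fused through C12–C21 to a cyclopentane (C12–C21–C20–C18–C25). That cyclopentane shares C12, C25 and C18 with a bicyclo[2.2.2]octanone (bridgeheads C14 and C25; bridges C13–C12, C16–C18 and C31–C30), which carries a γ-lactone (C25–C26–O27–C28–C30).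

There are nine stereocentres. C9, C22, C21 and C12 are contiguous on ring B. C12, C25 and C18 are three contiguous all-carbon quaternary centres, and C14 is a fourth. C30 and C31 are neighbours on one bridge, with the C31 hydroxyl anti to the lactone carbon C28.

The fragile groups are the β-hydroxy γ-lactone (retro-aldol, epimerisable C30), the tertiary C22 alcohol and the ring A enoate. The C16 ketone is hindered and cannot enolise.

The real difficulty is the quaternary array C12/C25/C18/C14 inside a cage. In addition, a cis dienophile cannot deliver the target's C25/C30 arrangement directly.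

The key step exploits one feature. C18 and C25 are adjacent quaternary carbons common to the cyclopentane and to the ring C14–C16–C18–C25–C30–C31, which is oxygenated at C16 and C31. This is the retron of an intramolecular [4+2] between a 1,3-dioxygenated diene and a butenolide joined by the tether C20–C21–C12.

## Logic of the disconnections

**36 to 34 and 33.** The C31–H bond and the C30 configuration are set last. The reason is that the cycloaddition can only give both centres inverted, so they must pass through an sp2 or enolisable stage. Cutting here removes the last two stereochemical problems from the cage synthesis. The forward step needs hydride delivery to C31 from the face of the C12–C13 bridge and a thermodynamic epimerisation at C30.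

**33 and 32 to 30.** The C7=C8 double bond is removed. Ring A then cannot act as a second dienophile or Michael acceptor, and it survives the desulfurisation. The forward demand is regioselective enolisation at C7 in the presence of the hindered C30–H.

**30 to 29 to 28.** The C13–H bond is traced to a C13–S bond, and the bond C13–C14 is cut. This opens the bicyclo[2.2.2]octane to a cyclohexene carrying a latent C13 cation and a C16 enol ether. The forward step needs a thiophile that ionises the dithioacetal without attacking the enol ether.

**28 to 27.** The bonds C18–C25 and C31–C30 are cut. This removes two rings, four stereocentres and the vicinal quaternary pair at once. The forward cycloaddition must proceed through the exo-lactone mode on the convex face, and the diene must have a defined geometry at C18=C16.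

**27 to 26, then to 20 and 23.** The O17–Si bond and the C20–H bond are traced to an enone, and C20=C18 is cut by an aldol condensation. The enol ether geometry then follows from an s-cis 1,4-hydrosilylation. No strong base is used in the presence of the acidic butenolide. The forward demands are a chemoselective hydrosilylation and no epimerisation of C21 in 20.

**20 to 19, 18, 17, then to 14 and 16.** The two C13–S bonds are traced to the aldehyde, and the bond C12–C25 is cut. This separates the butenolide from ring B. The forward step needs C-selective vinylic substitution on the face of C20.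

**14 to 12, 10, 9 and 8.** The lactone bond O4–C5, the two C2–CH3 bonds and the C12=C13 bond are cut. Ring A and the formyl carbon are thereby reduced to an ester, an allyl group and a ketone. The forward demand is double methyl addition to a hindered ester.

**8 to 7 to 6, then to 5 and 4.** The bond C21–C22 is cut by a retro-aldol and C9–C10 by a retro-Michael. Ring B falls to two acyclic pieces, and C9 becomes the single centre set by a catalyst. The aldol must stop at the ketol and must relay C9 to C22 and C21.

**4 to 1; 16 to 15; 23 to 21.** These are functional-group changes only. They lead to a protected propanediol, tetronic acid and pentan-3-one.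

## Other disconnections considered

**Alternative 1:** The cut is the C26–O27 bond, so the γ-lactone is made last from the acid A2. In the forward step Pd(OAc)2, an amino-acid-derived ligand and a peroxide oxidant would activate a C–H bond of the C26 methyl through the C28 carboxylate, giving A1.

- In favour: C25 is a β-quaternary carbon, the best substrate class for carboxylate-directed γ-C–H lactonisation. C26 is the only γ-carbon that carries hydrogen.
- Against: the divalent-palladium/peroxide system must tolerate a free tertiary alcohol, an enoate and a β-silyloxy acid that can eliminate. The carboxylate also sits in a very crowded cage.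
- Comparison: the cage would have to be built with an acyclic, less reactive and conformationally free dienophile, so the exo/endo control that the butenolide ring provides is lost. Step economy is about equal.
- Where it is better: the upstream chemistry never meets the acidic γ-protons of a butenolide.

**Alternative 2:** The cut is the C12–C25 bond. The forward step uses Fe(acac)3/PhSiH3 to transfer a hydrogen atom to C11 of the ring B alkene of A4. The tertiary C12 radical then adds 6-exo to C25 of the dearomatised phthalide, giving A3.

- In favour: it is convergent, because a flat aromatic piece carries nine carbons. The radical bond formation has an early transition state and tolerates congestion and free hydroxyl groups.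
- Against: C14 must first be set in a dearomatising C-alkylation. The radical must add cis to the C20 arm on ring B, which is the more hindered face. C18 remains a C–H centre that still has to be quaternised by a later C18–C20 ring closure.
- Comparison: the chosen plan forms C18–C25 and the cyclopentane in the same event and sets four centres by orbital symmetry, whereas the radical plan sets two under steric control.
- Where it is equal or better: convergence, and the mildness of forming the C12–C25 bond.

**Alternative 3:** The cut is the C11–C12 bond. In the forward step KOtBu would convert the phenol A6 into its phenoxide, whose para carbon C12 displaces iodide at C11, giving the spiro dienone A5.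

- In favour: a fully substituted arene delivers C12, C13, C14, C25, C30, C31 and the lactone in one robust piece. Ring B and the spiro quaternary carbon form in a simple base-mediated step.
- Against: C9, C22, C21 and C18 must be set on an open chain before ring B exists. The sense of dearomatisation (which dienone arm ends up cis to C20) depends on an aryl rotamer. O-alkylation competes. The cage still requires a Michael/Claisen sequence, and the chlorine must be removed.
- Comparison: the mechanism is ionic and stepwise. The chosen plan uses ring B as the stereochemical template, and this one does not.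
- Where it is better: it avoids a sensitive bis(silyloxy)diene altogether.

Key step: step 20

**Remarks on the chemistry (assumptions)**

- The sense of induction in step 4 is assumed by analogy; the pseudoenantiomeric cupreine catalyst would be used if the opposite sense were found.
- The C16 enol ether is carried as a triethylsilyl ether, a spectator change that follows from the hydrosilylation in step 19.
- A check of the cycloaddition pair 27/28 required no change of any stereodescriptor. With the tether and the C31 silyloxy group both outside the s-cis diene and the lactone exo, C18 and C25 come out as in 36, and C30 and C31 come out inverted.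
- Ring B is assembled enantioselectively from 5 and 4, because a preformed racemic 2-methyl-4-oxocyclohexenecarboxylate has a configurationally labile stereocentre.

## Route

Step 1
Reactants: 1 3-[(4-methoxybenzyl)oxy]propan-1-ol
Product: 2 3-[(4-methoxybenzyl)oxy]propanal
Conditions: Dess–Martin periodinane, NaHCO3, CH2Cl2, 0 °C to rt
Reagents that add atoms: none
Why: Hypervalent-iodine oxidation of a primary alcohol stops at the aldehyde, and the buffered non-basic medium avoids β-elimination of the benzylic ether.

Step 2
Reactants: 2 3-[(4-methoxybenzyl)oxy]propanal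
Product: 3 5-[(4-methoxybenzyl)oxy]pent-1-en-3-ol (racemic)
Conditions: CH2=CHMgBr, THF, −78 °C; aq. NH4Cl
Reagents that add atoms: vinylmagnesium bromide, C=C[Mg]Br
Why: Grignard 1,2-addition to an aldehyde; the carbinol centre is removed in step 3, so no control is needed.

Step 3
Reactants: 3 5-[(4-methoxybenzyl)oxy]pent-1-en-3-ol
Product: 4 5-[(4-methoxybenzyl)oxy]pent-1-en-3-one
Conditions: Dess–Martin periodinane, NaHCO3, CH2Cl2, 0 °C; used at once
Reagents that add atoms: none
Why: Oxidation of an allylic alcohol to the vinyl ketone under neutral conditions; the enone is used fresh because it polymerises readily.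

Step 4
Reactants: 5 methyl 2-acetylpent-4-enoate; 4 5-[(4-methoxybenzyl)oxy]pent-1-en-3-one
Product: 6 methyl (2S)-2-acetyl-7-[(4-methoxybenzyl)oxy]-5-oxo-2-(prop-2-en-1-yl)heptanoate
Conditions: 9-O-benzylcupreidine (10 mol %), CH2Cl2, −20 °C
Reagents that add atoms: none
Why: Catalytic enantioselective Michael addition of an α-substituted β-keto ester to a vinyl ketone; the quinuclidine nitrogen forms the enolate and the 6'-hydroxyl binds the enone, so one enolate face adds and C9 is set as the only catalyst-controlled centre.

Step 5
Reactants: 6 methyl (2S)-2-acetyl-7-[(4-methoxybenzyl)oxy]-5-oxo-2-(prop-2-en-1-yl)heptanoate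
Product: 7 methyl (1S,2R,3S)-2-hydroxy-3-{[(4-methoxybenzyl)oxy]methyl}-2-methyl-4-oxo-1-(prop-2-en-1-yl)cyclohexane-1-carboxylate
Conditions: proline (30 mol %, enantiomer matched to 6), DMSO, 30 °C
Reagents that add atoms: none
Why: Hajos–Parrish-type enamine aldol cyclisation in which only the C21 enamine of the C12 ketone can reach the acetyl carbon C22 in a six-membered ring, and without acid or heat the ketol should not dehydrate. In the chair transition state the C23 methyl, the allyl group and the C20 arm are expected equatorial, while the flat ester and the new hydroxyl are axial and anti (dipole-minimised, no metal chelation), so C22–OH ends cis to the allyl group and C20 cis to the hydroxyl. C21 can equilibrate through the enamine to this all-equatorial arrangement.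

Step 6
Reactants: 7 ring B ketol
Product: 8 triethylsilyl ether of 7 at the C22 oxygen
Conditions: Et3SiOSO2CF3, 2,6-lutidine, CH2Cl2, −78 to 0 °C
Reagents that add atoms: triethylsilyl trifluoromethanesulfonate, CC[Si](CC)(CC)OS(=O)(=O)C(F)(F)F
Why: Silyl triflate silylation of a hindered tertiary alcohol at low temperature, which blocks retro-aldol cleavage and dehydration in all later steps.

Step 7
Reactants: 8 triethylsilyl ether of 7
Product: 9 C12 methoxymethylidene derivative of 8 (mixture of enol ether isomers)
Conditions: Ph3P(CH2OMe)Cl, KN(SiMe3)2, THF, 0 °C to rt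
Reagents that add atoms: (methoxymethyl)triphenylphosphonium chloride, COC[P+](c1ccccc1)(c1ccccc1)c1ccccc1.[Cl-]
Why: Wittig homologation of the ring ketone brings in C13 as a masked aldehyde; the hindered quaternary ester is not attacked, and the enol ether protects C12/C13 during the organometallic steps.

Step 8
Reactants: 9 enol ether ester
Product: 10 tertiary alcohol in which the C9 ester of 9 has become C(CH3)2OH
Conditions: MeLi, CeCl3, THF, −78 to 0 °C
Reagents that add atoms: methyllithium, [Li]C
Why: Double addition of the weakly basic methylcerium reagent to an ester, which also adds to the hindered and enolisable methyl ketone intermediate; the allyl group, enol ether and silyl ether are inert.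

Step 9
Reactants: 10 tertiary alcohol
Product: 12 1,5-diol with primary C5 hydroxyl and tertiary C2 hydroxyl, via alkylborane 11 (not isolated)
Conditions: 9-BBN-H, THF, 0 °C to rt; then NaOH, H2O2, 0 °C
Reagents that add atoms: hydrogen peroxide, OO
Why: Anti-Markovnikov hydroboration–oxidation; 9-BBN-H selects the monosubstituted alkene over the trisubstituted enol ether.

Step 10
Reactants: 12 1,5-diol
Product: 14 ring B carbaldehyde with the spiro δ-lactone in place (C12 epimers), via lactone enol ether 13 (not isolated)
Conditions: (n-Pr4N)RuO4 (5 mol %), N-methylmorpholine N-oxide, 4 Å MS, CH2Cl2, rt; then 1 M HCl, THF, 0 °C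
Reagents that add atoms: water, O
Why: Perruthenate oxidation of the primary alcohol gives the aldehyde, whose lactol with the tertiary C2 hydroxyl is oxidised on to the δ-lactone (ring A); brief aqueous acid then hydrolyses the methyl enol ether to the C13 aldehyde. The C12 configuration is irrelevant because it is enolised in step 12.

Step 11
Reactants: 15 tetronic acid
Product: 16 4-bromofuran-2(5H)-one
Conditions: (COBr)2, DMF (cat.), CH2Cl2, 0 °C to rt
Reagents that add atoms: oxalyl bromide, O=C(Br)C(=O)Br
Why: Vilsmeier-type conversion of the vinylogous acid into the vinylogous acyl bromide.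

Step 12
Reactants: 14 ring B carbaldehyde; 16 4-bromofuran-2(5H)-one
Product: 17 C12-quaternary aldehyde carrying the butenolide cis to the C20 arm
Conditions: KOtBu, THF, −78 °C; then 16, −78 to −20 °C
Reagents that add atoms: none
Why: Nucleophilic vinylic substitution (conjugate addition–elimination) of the potassium aldehyde enolate at the β-carbon of the bromobutenolide; the aldehyde α-proton is far more acidic than the lactone α-protons. In the ring B chair that keeps the spiro CMe2–O carbon and the silyloxy group equatorial, the C23 methyl is axial on the lower face and 1,3 to C12, so the electrophile is expected to enter on the upper face next to C20.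

Step 13
Reactants: 17 C12-quaternary aldehyde
Product: 18 primary C20 alcohol (in equilibrium with its lactol)
Conditions: DDQ, CH2Cl2–pH 7 buffer, 0 °C
Reagents that add atoms: none
Why: Oxidative cleavage of the 4-methoxybenzyl ether, done before sulfur is introduced so that no thioacetal is exposed to the quinone.

Step 14
Reactants: 18 primary alcohol
Product: 19 C13 bis(methylsulfanyl)methyl compound with free C20 hydroxyl
Conditions: MeSSiMe3, ZnI2 (cat.), CH2Cl2, 0 °C to rt; aq. citric acid
Reagents that add atoms: (methylthio)trimethylsilane, CS[Si](C)(C)C
Why: Mild Lewis-acid thioacetalisation of the aldehyde (or its lactol) with a silyl sulfide; the hindered β,β-disubstituted butenolide and the tertiary silyl ether should be untouched.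

Step 15
Reactants: 19 dithioacetal alcohol
Product: 20 C20 aldehyde
Conditions: SO3·pyridine, DMSO, i-Pr2NEt, CH2Cl2, −10 °C
Reagents that add atoms: none
Why: Parikh–Doering oxidation, chosen because activated DMSO does not oxidise or cleave a dithioacetal; the hindered tertiary C21–H should not epimerise with a bulky amine at low temperature.

Step 16
Reactants: 21 pentan-3-one
Product: 23 (E)-1-[(tert-butyldimethylsilyl)oxy]-2-methylpent-1-en-3-one, via sodium formyl enolate 22 (not isolated)
Conditions: NaH, HCO2Et, Et2O, 0 °C to rt; then t-BuMe2SiCl, THF–DMF, 0 °C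
Reagents that add atoms: ethyl formate, CCOC=O; tert-butyldimethylsilyl chloride, CC(C)(C)[Si](C)(C)Cl
Why: Claisen formylation of the symmetrical ketone followed by O-silylation of the β-keto aldehyde enolate, which is expected to give the E vinylogous silyl ester that places the silyloxy group on the outside of the later diene.

Step 17
Reactants: 23 vinylogous silyl ester; 20 C20 aldehyde
Product: 24 β-hydroxy ketone (mixture at C20 and C18)
Conditions: LiN(i-Pr)2, THF, −78 °C (23, 1.5 equiv); then 20, −78 °C; aq. NH4Cl
Reagents that add atoms: none
Why: Kinetic α'-deprotonation of the β-silyloxy enone at its ethyl group and aldol addition to the aldehyde, which is faster than proton transfer from the butenolide; both new centres become sp2 or CH2 later.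

Step 18
Reactants: 24 β-hydroxy ketone
Product: 26 cross-conjugated E dienone, via mesylate 25 (not isolated)
Conditions: MeSO2Cl, Et3N, CH2Cl2, 0 °C; then DBU, rt
Reagents that add atoms: none
Why: Mesylation and E1cB elimination give the more stable E enone C20=C18–C16=O.

Step 19
Reactants: 26 cross-conjugated dienone
Product: 27 triene with the (1E,3Z)-1-(tert-butyldimethylsilyloxy)-3-(triethylsilyloxy)diene tethered to the butenolide
Conditions: RhCl(PPh3)3 (2 mol %), Et3SiH, benzene, 50 °C
Reagents that add atoms: triethylsilane, CC[SiH](CC)CC
Why: Rhodium-catalysed 1,4-hydrosilylation of an enone with a monohydrosilane puts hydrogen on C20 and silicon on O17 through the s-cis conformer, so C20 ends cis to oxygen on the new C18=C16 bond and the tether lies outside the diene. The β-silyloxy enone half and the hindered butenolide are poorer hydride acceptors, and no base touches the acidic butenolide.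

Step 20
Reactants: 27 triene
Product: 28 tetracyclic silyl enol ether lactone
Conditions: toluene (0.01 M), BHT, Et3N (0.1 equiv), 130 °C, sealed tube
Reagents that add atoms: none
Why: Thermal, concerted but asynchronous normal-demand [4+2] cycloaddition: the HOMO of the diene C18=C16–C14=C31 (largest coefficient at C18) meets the LUMO of the butenolide C25=C30 (largest coefficient at the β-carbon C25), so C18–C25 forms ahead of C31–C30. The closest known reaction type is the intramolecular Diels–Alder reaction of 1-oxy-3-silyloxy dienes with tethered butenolides (tether at the diene terminus). The cyclopentane C12–C21–C20–C18–C25 closes as the tether ring across the new C18–C25 bond (fused mode, three-atom tether), and the cyclohexene C14–C16–C18–C25–C30–C31 closes by the [4+2] itself. C18 is fixed by the diene geometry (tether outside, methyl C19 inside). C25 is fixed by the cis attachment of C20 and C25 on ring B, which allows only the cis-fused bicycle and, of its two faces, the convex one anti to C11 and C22 and syn to C13. C30 follows from suprafacial addition to the cis butenolide, and C31 from the outside silyloxy group combined with the exo lactone. The step needs exo-lactone selectivity and one π-face: the endo-lactone mode would require a trans-fused bicycle between two quaternary carbons, and the concave approach would stack the new ring under ring B. The quaternary C12 (gem-disubstituent effect) offsets the cost of joining three fully substituted carbons, the saturated ring A offers no second dienophile, and C30 and C31 are expected opposite to 36, which is accepted because step 26 re-sets both.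

Step 21
Reactants: 28 tetracyclic silyl enol ether lactone
Product: 29 cage ketone with a methylsulfanyl group at C13 (C13 epimers)
Conditions: Me2S(SMe)BF4, CH2Cl2, −78 to 0 °C
Reagents that add atoms: none
Why: The thiophilic sulfonium salt methylthiolates one sulfur of the dithioacetal, which leaves as dimethyl disulfide, and the thionium ion at C13 is captured by the C16 silyl enol ether at C14 (thionium–enol silane cyclisation). C13 is held on the same face as C14, so only the bicyclo[2.2.2]octane can form, and C14 is set by that geometry.

Step 22
Reactants: 29 cage ketone sulfide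
Product: 30 cage ketone with C13 as CH2
Conditions: NiCl2·6H2O, NaBH4, MeOH–THF, 0 °C
Reagents that add atoms: none
Why: Nickel boride hydrogenolysis of the C–S bond; the C16 ketone lies between two quaternary carbons and should resist borohydride, and lactones and silyl ethers are inert.

Step 23
Reactants: 30 cage ketone
Product: 32 ring A α,β-unsaturated δ-lactone, via selenide 31 (not isolated)
Conditions: LiN(i-Pr)2 (1.1 equiv), THF, −78 °C; PhSeBr; then H2O2, pyridine, CH2Cl2, 0 °C to rt
Reagents that add atoms: none
Why: Kinetic enolisation at the unhindered C7 methylene (C30–H is tertiary and buried, C16 has no α-hydrogen), selenenylation and selenoxide syn-elimination towards C8; sulfur is already gone, so the peroxide has nothing else to oxidise.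

Step 24
Reactants: 32 unsaturated lactone bis(silyl ether)
Product: 33 diol with free C22 and C31 hydroxyls
Conditions: HF·pyridine, pyridine, THF, 0 °C to rt
Reagents that add atoms: none
Why: Buffered fluoride cleavage of both silyl ethers without touching the enoate or the lactones.

Step 25
Reactants: 33 diol
Product: 34 β-keto lactone (C31 ketone)
Conditions: Dess–Martin periodinane, NaHCO3, CH2Cl2, 0 °C; used at once
Reagents that add atoms: none
Why: Oxidation of the only secondary alcohol; the tertiary C22 hydroxyl is inert, and neutral conditions should keep C30 as formed in step 20 for the short time before step 26.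

Step 26
Reactants: 34 β-keto lactone
Product: 36 target compound CNP0360620.3, via cis-hydroxy lactone 35 (not isolated)
Conditions: NaBH4, CeCl3·7H2O, MeOH–THF, −78 °C; then DBU, toluene, 50 °C
Reagents that add atoms: none
Why: In 34 the lactone carbon C28 still points to the side of the C16–C18 bridge and nearly eclipses that face of the C31 carbonyl, so hydride should enter from the side of the C12–C13 bridge and place the hydroxyl syn to the C16 ketone as in 36. The resulting cis (eclipsed) β-hydroxy lactone 35 is then epimerised at the acidic C30 to the anti arrangement, which is the thermodynamically preferred one on a bicyclo[2.2.2]octane bridge. The hindered C16 ketone and the enoate should not react with borohydride at −78 °C.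

## Compound list

1 | 3-[(4-methoxybenzyl)oxy]propan-1-ol | COc1ccc(COCCCO)cc1 | starting material
2 | 3-[(4-methoxybenzyl)oxy]propanal | COc1ccc(COCCC=O)cc1 | intermediate
3 | 5-[(4-methoxybenzyl)oxy]pent-1-en-3-ol (racemic) | C=CC(O)CCOCc1ccc(OC)cc1 | intermediate
4 | 5-[(4-methoxybenzyl)oxy]pent-1-en-3-one | C=CC(=O)CCOCc1ccc(OC)cc1 | intermediate
5 | methyl 2-acetylpent-4-enoate | C=CCC(C(C)=O)C(=O)OC | starting material
6 | methyl (2S)-2-acetyl-7-[(4-methoxybenzyl)oxy]-5-oxo-2-(prop-2-en-1-yl)heptanoate | C=CC[C@@](C(C)=O)(C(=O)OC)CCC(=O)CCOCc1ccc(OC)cc1 | intermediate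
7 | methyl (1S,2R,3S)-2-hydroxy-3-{[(4-methoxybenzyl)oxy]methyl}-2-methyl-4-oxo-1-(prop-2-en-1-yl)cyclohexane-1-carboxylate (ring B ketol) | C=CC[C@@]1(C(=O)OC)CCC(=O)[C@@H](COCc2ccc(OC)cc2)[C@@]1(C)O | intermediate
8 | C22 triethylsilyl ether of 7 | C=CC[C@@]1(C(=O)OC)CCC(=O)[C@@H](COCc2ccc(OC)cc2)[C@@]1(C)O[Si](CC)(CC)CC | intermediate
9 | C12 methoxymethylidene derivative of 8 (enol ether isomers) | C=CC[C@@]1(C(=O)OC)CCC(=COC)[C@@H](COCc2ccc(OC)cc2)[C@@]1(C)O[Si](CC)(CC)CC | intermediate
10 | tertiary alcohol: C9 bears C(CH3)2OH and allyl | C=CC[C@@]1(C(C)(C)O)CCC(=COC)[C@@H](COCc2ccc(OC)cc2)[C@@]1(C)O[Si](CC)(CC)CC | intermediate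
11 | B-alkyl-9-borabicyclo[3.3.1]nonane adduct of 10 | C(CCB1C2CCCC1CCC2)[C@@]3(C(C)(C)O)CCC(=COC)[C@@H](COCc4ccc(OC)cc4)[C@@]3(C)O[Si](CC)(CC)CC | intermediate (not isolated)
12 | 1,5-diol (primary C5–OH, tertiary C2–OH) | OCCC[C@@]1(C(C)(C)O)CCC(=COC)[C@@H](COCc2ccc(OC)cc2)[C@@]1(C)O[Si](CC)(CC)CC | intermediate
13 | spiro δ-lactone enol ether | CC1(C)OC(=O)CC[C@]12CCC(=COC)[C@@H](COCc3ccc(OC)cc3)[C@@]2(C)O[Si](CC)(CC)CC | intermediate (not isolated)
14 | ring B carbaldehyde with spiro δ-lactone (C12 epimers) | CC1(C)OC(=O)CC[C@]12CCC(C=O)[C@@H](COCc3ccc(OC)cc3)[C@@]2(C)O[Si](CC)(CC)CC | intermediate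
15 | tetronic acid | O=C1CC(=O)CO1 | starting material
16 | 4-bromofuran-2(5H)-one | BrC1=CC(=O)OC1 | intermediate
17 | C12-quaternary aldehyde with butenolide cis to the C20 arm | CC1(C)OC(=O)CC[C@]12CC[C@@](C=O)(C3=CC(=O)OC3)[C@@H](COCc4ccc(OC)cc4)[C@@]2(C)O[Si](CC)(CC)CC | intermediate
18 | C20 primary alcohol of 17 (lactol tautomer possible) | CC1(C)OC(=O)CC[C@]12CC[C@@](C=O)(C3=CC(=O)OC3)[C@@H](CO)[C@@]2(C)O[Si](CC)(CC)CC | intermediate
19 | C13 dimethyl dithioacetal with C20 hydroxyl | CC1(C)OC(=O)CC[C@]12CC[C@@](C(SC)SC)(C3=CC(=O)OC3)[C@@H](CO)[C@@]2(C)O[Si](CC)(CC)CC | intermediate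
20 | C20 aldehyde | CC1(C)OC(=O)CC[C@]12CC[C@@](C(SC)SC)(C3=CC(=O)OC3)[C@@H](C=O)[C@@]2(C)O[Si](CC)(CC)CC | intermediate
21 | pentan-3-one | CCC(=O)CC | starting material
22 | sodium 2-methyl-3-oxopent-1-en-1-olate | CCC(=O)C(C)=C[O-].[Na+] | intermediate (not isolated)
23 | (E)-1-[(tert-butyldimethylsilyl)oxy]-2-methylpent-1-en-3-one | CCC(=O)/C(C)=C/O[Si](C)(C)C(C)(C)C | intermediate
24 | aldol adduct (β-hydroxy ketone; mixture at C20 and C18) | CC1(C)OC(=O)CC[C@]12CC[C@@](C(SC)SC)(C3=CC(=O)OC3)[C@@H](C(O)C(C)C(=O)/C(C)=C/O[Si](C)(C)C(C)(C)C)[C@@]2(C)O[Si](CC)(CC)CC | intermediate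
25 | C20 mesylate of 24 | CC1(C)OC(=O)CC[C@]12CC[C@@](C(SC)SC)(C3=CC(=O)OC3)[C@@H](C(OS(C)(=O)=O)C(C)C(=O)/C(C)=C/O[Si](C)(C)C(C)(C)C)[C@@]2(C)O[Si](CC)(CC)CC | intermediate (not isolated)
26 | cross-conjugated E dienone | CC1(C)OC(=O)CC[C@]12CC[C@@](C(SC)SC)(C3=CC(=O)OC3)[C@@H](/C=C(\C)C(=O)/C(C)=C/O[Si](C)(C)C(C)(C)C)[C@@]2(C)O[Si](CC)(CC)CC | intermediate
27 | triene: ring B butenolide tethered to the (1E,3Z)-1,3-bis(silyloxy)diene | CC1(C)OC(=O)CC[C@]12CC[C@@](C(SC)SC)(C3=CC(=O)OC3)[C@@H](C/C(C)=C(O[Si](CC)(CC)CC)/C(C)=C/O[Si](C)(C)C(C)(C)C)[C@@]2(C)O[Si](CC)(CC)CC | intermediate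
28 | tetracyclic silyl enol ether lactone (cycloadduct) | CC1(C)OC(=O)CC[C@]12CC[C@]3(C(SC)SC)[C@H]([C@@]2(C)O[Si](CC)(CC)CC)C[C@@]4(C)C(O[Si](CC)(CC)CC)=C(C)[C@@H](O[Si](C)(C)C(C)(C)C)[C@@H]5C(=O)OC[C@]345 | intermediate
29 | cage ketone with C13 methylsulfanyl group (C13 epimers) | CC1(C)OC(=O)CC[C@]12CC[C@]13C(SC)[C@]4(C)C(=O)[C@](C)(C[C@H]1[C@@]2(C)O[Si](CC)(CC)CC)[C@]31COC(=O)[C@H]1[C@@H]4O[Si](C)(C)C(C)(C)C | intermediate
30 | cage ketone (C13 methylene; C22 and C31 silyl ethers; ring A saturated) | CC1(C)OC(=O)CC[C@]12CC[C@]13C[C@]4(C)C(=O)[C@](C)(C[C@H]1[C@@]2(C)O[Si](CC)(CC)CC)[C@]31COC(=O)[C@H]1[C@@H]4O[Si](C)(C)C(C)(C)C | intermediate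
31 | C7 phenylselanyl lactone | CC1(C)OC(=O)C([Se]c5ccccc5)C[C@]12CC[C@]13C[C@]4(C)C(=O)[C@](C)(C[C@H]1[C@@]2(C)O[Si](CC)(CC)CC)[C@]31COC(=O)[C@H]1[C@@H]4O[Si](C)(C)C(C)(C)C | intermediate (not isolated)
32 | ring A unsaturated lactone bis(silyl ether) | CC1(C)OC(=O)C=C[C@]12CC[C@]13C[C@]4(C)C(=O)[C@](C)(C[C@H]1[C@@]2(C)O[Si](CC)(CC)CC)[C@]31COC(=O)[C@H]1[C@@H]4O[Si](C)(C)C(C)(C)C | intermediate
33 | diol (C30 and C31 as formed in the cycloaddition) | CC1(C)OC(=O)C=C[C@]12CC[C@]13C[C@]4(C)C(=O)[C@](C)(C[C@H]1[C@@]2(C)O)[C@]31COC(=O)[C@H]1[C@@H]4O | intermediate
34 | β-keto lactone | CC1(C)OC(=O)C=C[C@]12CC[C@]13C[C@]4(C)C(=O)[C@](C)(C[C@H]1[C@@]2(C)O)[C@]31COC(=O)[C@H]1C4=O | intermediate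
35 | C30 epimer of the target (cis β-hydroxy lactone) | CC1(C)OC(=O)C=C[C@]12CC[C@]13C[C@]4(C)C(=O)[C@](C)(C[C@H]1[C@@]2(C)O)[C@]31COC(=O)[C@H]1[C@H]4O | intermediate (not isolated)
36 | CNP0360620.3 | CC1(C)OC(=O)C=C[C@]12CC[C@]13C[C@]4(C)C(=O)[C@](C)(C[C@H]1[C@@]2(C)O)[C@]31COC(=O)[C@@H]1[C@H]4O | target

## Step count and least certain steps

Total: 26 steps. Longest linear sequence: 24 steps (1 to 10, 12 to 15, 17 to 26); steps 11 and 16 prepare the two side fragments.

**Step 20 (key step).** The cycloaddition may be too slow to compete with thermal decomposition or hydrolysis of the triethylsilyl enol ether, because three contiguous fully substituted carbons are joined and the diene has an inside methyl group. Loss of π-facial control would show as a second cis-fused adduct. Fallback: replace the thermal concerted process by an anionic stepwise double Michael addition. It sets out from 27. KOtBu in THF at −78 °C cleaves the C16 silyl enol ether to the potassium dienolate. C18 then adds to C25, the lactone enolate adds to C31, and the new C16 enolate is trapped with Et3SiCl. This comes back to the route at 28 and makes no new isolable compound.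

**Step 5.** The ketol may dehydrate to the enone, the aldol may close in the other sense (acetyl methyl onto C12), or the axial/equatorial preference at C9 may be too weak to relay the configuration to C22. Fallback: give up ketol isolation and install the C22 oxygen afterwards. It sets out from 6. Pyrrolidinium acetate gives the Robinson enone F1. Nucleophilic epoxidation (t-BuOOH, DBU) gives the epoxy ketone F2. SmI2 in THF–MeOH at −78 °C cleaves the Cα–O bond and, after base equilibration of C21, returns to the route at 7. The facial sense of the epoxidation depends on the same C9 bias and would have to be checked.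

**Step 12.** O-vinylation of the hindered enolate may compete, or the electrophile may enter on the face away from C20, because the chair preference of ring B is finely balanced. Fallback: deliver the butenolide from the C20 oxygen. It sets out from 14. DDQ gives the hydroxy aldehyde F3 (lactol tautomer). O-vinylation with 16 (DABCO catalyst, i-Pr2NEt, MeCN) gives the tetronate ether F4. KOtBu at −40 °C then forms the aldehyde enolate, which adds to C25 through a five-membered transition state and expels the C20 alkoxide, an O-to-C transfer analogous to a Truce–Smiles rearrangement. This can only give the cis product, and it comes back to the route at 18.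

**Step 19.** The dithioacetal may slow the rhodium catalyst, hydride may be delivered to the butenolide, or the enone may react through the s-trans conformer and give the wrong enol ether geometry. Fallback: separate reduction from silylation. It sets out from 26. [(Ph3P)CuH]6 in wet benzene gives the saturated ketone F5. KN(SiMe3)2 and Et3SiCl at −78 °C then enolise the only α'-hydrogen (C18), with allylic 1,3-strain placing the bulky C20 chain cis to oxygen. This comes back to the route at 27. The butenolide may be silylated in passing and should revert on buffered work-up.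

**Step 26.** The β-keto lactone may epimerise at C30 before it is reduced, after which hydride would enter from the wrong face. Alternatively, base treatment may cause retro-aldol opening instead of clean epimerisation. Fallback: bring the C31 oxygen in from the open face of an alkene instead of delivering hydride to a ketone. It sets out from 30. KN(SiMe3)2 causes β-elimination of the C31 silyloxide to give the cage enoate F6. t-BuOOH with DBU epoxidises on the face of the C16–C18 bridge to give F7. LiN(i-Pr)2/PhSeBr (selenide F8) and then H2O2 give the ring A unsaturated epoxide F9; the epoxy lactone has no α-hydrogen. SmI2 in THF–MeOH at −78 °C cleaves the C30–O bond to give the C22 silyl ether F10 (with DBU equilibration of C30 if needed). HF·pyridine then comes back to the route at 36.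

## Further compounds

F0 | step 20 | none | none
F1 | step 5 | methyl (S)-1-allyl-3-{[(4-methoxybenzyl)oxy]methyl}-2-methyl-4-oxocyclohex-2-ene-1-carboxylate | C=CC[C@@]1(C(=O)OC)CCC(=O)C(COCc2ccc(OC)cc2)=C1C
F2 | step 5 | C21,C22-epoxy ketone of F1 (oxygen cis to the allyl group) | C=CC[C@@]1(C(=O)OC)CCC(=O)[C@@]2(COCc3ccc(OC)cc3)O[C@@]12C
F3 | step 12 | C20 hydroxy aldehyde from 14 (lactol tautomer) | CC1(C)OC(=O)CC[C@]12CCC(C=O)[C@@H](CO)[C@@]2(C)O[Si](CC)(CC)CC
F4 | step 12 | C20 O-(5-oxo-2,5-dihydrofuran-3-yl) ether of F3 | CC1(C)OC(=O)CC[C@]12CCC(C=O)[C@@H](COC3=CC(=O)OC3)[C@@]2(C)O[Si](CC)(CC)CC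
F5 | step 19 | saturated β-silyloxy enone (C20 methylene, C18–H) | CC1(C)OC(=O)CC[C@]12CC[C@@](C(SC)SC)(C3=CC(=O)OC3)[C@@H](CC(C)C(=O)/C(C)=C/O[Si](C)(C)C(C)(C)C)[C@@]2(C)O[Si](CC)(CC)CC
F6 | step 26 | cage C30=C31 unsaturated γ-lactone (C22 triethylsilyl ether) | CC1(C)OC(=O)CC[C@]12CC[C@]13C[C@]4(C)C(=O)[C@](C)(C[C@H]1[C@@]2(C)O[Si](CC)(CC)CC)[C@]31COC(=O)C1=C4
F7 | step 26 | C30,C31-epoxy lactone | CC1(C)OC(=O)CC[C@]12CC[C@]13C[C@]4(C)C(=O)[C@](C)(C[C@H]1[C@@]2(C)O[Si](CC)(CC)CC)[C@]31COC(=O)[C@@]15O[C@@H]45
F8 | step 26 | C7 phenylselanyl derivative of F7 | CC1(C)OC(=O)C([Se]c6ccccc6)C[C@]12CC[C@]13C[C@]4(C)C(=O)[C@](C)(C[C@H]1[C@@]2(C)O[Si](CC)(CC)CC)[C@]31COC(=O)[C@@]15O[C@@H]45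
F9 | step 26 | ring A unsaturated epoxy lactone | CC1(C)OC(=O)C=C[C@]12CC[C@]13C[C@]4(C)C(=O)[C@](C)(C[C@H]1[C@@]2(C)O[Si](CC)(CC)CC)[C@]31COC(=O)[C@@]15O[C@@H]45
F10 | step 26 | C22 triethylsilyl ether of the target | CC1(C)OC(=O)C=C[C@]12CC[C@]13C[C@]4(C)C(=O)[C@](C)(C[C@H]1[C@@]2(C)O[Si](CC)(CC)CC)[C@]31COC(=O)[C@@H]1[C@H]4O
A1 | alternative 1 | C31 tert-butyldimethylsilyl ether of the target | CC1(C)OC(=O)C=C[C@]12CC[C@]13C[C@]4(C)C(=O)[C@](C)(C[C@H]1[C@@]2(C)O)[C@]31COC(=O)[C@@H]1[C@H]4O[Si](C)(C)C(C)(C)C
A2 | alternative 1 | seco acid with C26 methyl and C28 carboxylic acid | CC1(C)OC(=O)C=C[C@]12CC[C@]13C[C@]4(C)C(=O)[C@](C)(C[C@H]1[C@@]2(C)O)[C@@]3(C)[C@H](C(=O)O)[C@H]4O[Si](C)(C)C(C)(C)C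
A3 | alternative 2 | bicyclo[2.2.2]octanone with enolised β-keto lactone | CC1(C)OC(=O)CC[C@]12CC[C@]3(C[C@]4(C)C(=O)[C@@H](C)[C@]35COC(=O)C5=C4O)[C@@H](CO[Si](C)(C)C(C)(C)C)[C@@]2(C)O
A4 | alternative 2 | ring B C11=C12 alkene carrying the C14-alkylated dearomatised phthalide | CC1(C)OC(=O)CC[C@]12CC=C(C[C@]3(C)C(=O)C(C)=C4COC(=O)C4=C3O)[C@@H](CO[Si](C)(C)C(C)(C)C)[C@@]2(C)O
A5 | alternative 3 | spiro cyclohexadienone lactone | CC1(C)OC(=O)CC[C@]12CC[C@]3(C(Cl)=C(C)C(=O)C4=C3COC4=O)[C@@H](C[C@@H](C)C(=O)OC)[C@@]2(C)O[Si](CC)(CC)CC
A6 | alternative 3 | phenolic phthalide with the C11 iodide side chain | CC1(C)OC(=O)CC[C@@]1(CCI)[C@](C)(O[Si](CC)(CC)CC)[C@H](C[C@@H](C)C(=O)OC)c2c(Cl)c(C)c(O)c3C(=O)OCc23
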